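## Retrosynthetic overview
1. Both O-heterocycles of the (2S)-flavanone are opened at once. The pyranone is cut at O1–C2 (asymmetric 6-endo-trig oxa-Michael) and the furan at O1–C2 (5-endo-dig hydroalkoxylation). This gives an acyclic alkynyl bis-phenol chalcone.
2. The aryl–alkyne bond is cut (Sonogashira) to 4-ethynylanisole and an unprotected 3-iodo-4,2'-dihydroxy-4'-methoxychalcone. Coupling and both ring closures then run in one flask.
3. The enone C=C is cut (Claisen–Schmidt) to paeonol and 4-hydroxy-3-iodobenzaldehyde.
4. Ring order in the flask: the furan closes first, because the free para-OH would deactivate the enone and make C2 labile. The pyranone closes second and sets the only stereocentre in the last bond formed. No protecting groups are used.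

The commercial 3,5-bis(trifluoromethyl)phenyl thiourea catalyst (quinine- or quinidine-derived, 9-epi series) is chosen as whichever of the two pseudo-enantiomers gives the (2S) product; the sense is checked on the first run (chiral HPLC; CD of a 2S-flavanone is positive near 330 nm and negative near 290 nm).

## Route

Step 1
Reactants: 1 paeonol, 1-(2-hydroxy-4-methoxyphenyl)ethan-1-one; 2 4-hydroxy-3-iodobenzaldehyde
Product: 3 (E)-3-(4-hydroxy-3-iodophenyl)-1-(2-hydroxy-4-methoxyphenyl)prop-2-en-1-one
Conditions: KOH (50% aq, 8 equiv), EtOH, 25→45 °C, 36 h; then 2 M HCl, 0 °C, pH 4; recrystallise (EtOH/H2O)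
Reagents that add atoms: none
Why: Claisen–Schmidt (crossed aldol) condensation in which only ketone 1 can enolise, E1cB loss of water gives the conjugated E-enone, the aryl iodide is inert, and the bis-phenoxide formed in strong base stays open-chain, so cold acidification precipitates the chalcone and not the flavanone.

Step 2
Reactants: 3 (E)-3-(4-hydroxy-3-iodophenyl)-1-(2-hydroxy-4-methoxyphenyl)prop-2-en-1-one; 4 4-ethynylanisole (1-ethynyl-4-methoxybenzene, 1.2 equiv)
Product: 7 (2S)-7-methoxy-2-[2-(4-methoxyphenyl)-1-benzofuran-5-yl]-2,3-dihydro-4H-chromen-4-one, via alkynyl bis-phenol chalcone 5 (not isolated), via benzofuranyl chalcone 6 (not isolated)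
Conditions: (i) PdCl2(PPh3)2 (1 mol %), CuI (2 mol %), Et3N (3 equiv), degassed THF, 25→55 °C, 6 h; (ii) evaporate in the flask, PhMe, thiol-silica scavenger, 4 Å MS; (iii) quinine- or quinidine-derived 3,5-(CF3)2C6H3-thiourea (20 mol %) of the handedness that delivers the (2S)-flavanone, 25 °C, 72–96 h, same flask; silica chromatography (recovered 6 recycled), recrystallise (EtOH) to ≥99% ee
Reagents that add atoms: none
Why: Proposed new method: a three-catalyst relay in one flask joins two known reaction types, first the Pd/Cu domino Sonogashira coupling/5-endo-dig heteroannulation of an o-iodophenol (oxidative addition into the C–I bond of 3, alkynyl transfer from the copper acetylide of 4 to give 5, then π-activation of the anisyl-polarised alkyne for attack by the acidic para-enone phenol to give 6, while the chelated 2'-OH is inert to Et3N in an aprotic solvent) and second the bifunctional cinchona-thiourea intramolecular oxa-Michael addition (biomimetic chalcone-to-flavanone isomerisation), where the thiourea H-bonds the enone carbonyl and the quinuclidine deprotonates the 2'-OH so that the phenoxide adds 6-endo-trig to the Si face of C-β and sets (2S); the closest known reaction type is the one-pot relay of a cinchona H-bond-donor Michael addition with a coinage-metal alkyne hydroalkoxylation, and closing the furan first removes the para-OH that would otherwise racemise C2 by quinone-methide ring opening.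

## Compound list
1 | paeonol, 1-(2-hydroxy-4-methoxyphenyl)ethan-1-one | CC(=O)c1ccc(OC)cc1O | starting material
2 | 4-hydroxy-3-iodobenzaldehyde | O=Cc1ccc(O)c(I)c1 | starting material
3 | (E)-3-(4-hydroxy-3-iodophenyl)-1-(2-hydroxy-4-methoxyphenyl)prop-2-en-1-one | COc1ccc(C(=O)/C=C/c2ccc(O)c(I)c2)c(O)c1 | intermediate
4 | 4-ethynylanisole | C#Cc1ccc(OC)cc1 | starting material
5 | (E)-3-{4-hydroxy-3-[(4-methoxyphenyl)ethynyl]phenyl}-1-(2-hydroxy-4-methoxyphenyl)prop-2-en-1-one | COc1ccc(C#Cc2cc(/C=C/C(=O)c3ccc(OC)cc3O)ccc2O)cc1 | intermediate
6 | (E)-1-(2-hydroxy-4-methoxyphenyl)-3-[2-(4-methoxyphenyl)-1-benzofuran-5-yl]prop-2-en-1-one | COc1ccc(-c2cc3cc(/C=C/C(=O)c4ccc(OC)cc4O)ccc3o2)cc1 | intermediate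
7 | (2S)-7-methoxy-2-[2-(4-methoxyphenyl)-1-benzofuran-5-yl]-2,3-dihydro-4H-chromen-4-one | COc1ccc(-c2cc3cc([C@@H]4CC(=O)c5ccc(OC)cc5O4)ccc3o2)cc1 | target

Total step count: 2. Longest linear sequence: 2.

## Steps most likely to fail
The route has only two steps, so step 2 is entered twice, once for each of its independent stages.

**1) Step 2, oxa-Michael stage.**
- The enone carries no activating group and is made less electrophilic by the 4'-OMe group.
- The closure is reversible, so conversion may stop near 80–90%.
- The ee of the crude product may be only moderate, and leftover iodide or metal can bind the thiourea.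
- The fallback sets out from 6 and comes back at 7.
- The first-stage mixture is worked up and 6 is closed without stereocontrol (NaOAc, EtOH, reflux). This gives racemic 7-methoxy-2-[2-(4-methoxyphenyl)-1-benzofuran-5-yl]chroman-4-one F1.
- The racemate is then resolved kinetically by asymmetric transfer hydrogenation ([Cp*RhCl((R,R)-TsDPEN)] 0.5 mol %, HCO2H/Et3N, EtOAc, 25 °C, stopped at about 55% conversion).
- The (R,R)-catalyst makes (4R)-benzylic alcohols and is matched only with the (2R)-ketone. That ketone is reduced to (2R,4R)-cis-7-methoxy-2-[2-(4-methoxyphenyl)-1-benzofuran-5-yl]chroman-4-ol F2.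
- The untouched (2S)-ketone is separated on silica as 7. The yield ceiling of this fallback is 50%.

**2) Step 2, coupling/heteroannulation stage.**
- The unprotected bis-phenol enone may close early to racemic flavanone on warming with amine.
- The 5-endo-dig closure may stall at 5, or alkyne homocoupling may use up 4.
- The fallback sets out from 2 and 4 and comes back at 6.
- The Pd/Cu domino (PdCl2(PPh3)2, CuI, Et3N, DMF, 60 °C) is run on aldehyde 2, which has neither an enone nor a second phenol. This gives 2-(4-methoxyphenyl)-1-benzofuran-5-carbaldehyde F3.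
- This non-phenolic aldehyde condenses cleanly with 1 (KOH, EtOH, 25 °C; then HCl) to give 6.
- Compound 6 is crystallised free of metals and salts and then given to the chiral catalyst in toluene as in stage (iii).

**3) Step 1.**
- In base, aldehyde 2 is present as its para-phenoxide and is a poor electrophile. The condensation can therefore be slow and low-yielding.
- The fallback sets out from 2 and comes back at 3.
- The phenol is masked (MOMCl, iPr2NEt, CH2Cl2, 0 °C) to give 3-iodo-4-(methoxymethoxy)benzaldehyde F4.
- F4 is condensed with 1 (KOH, EtOH, 25 °C; then HCl to pH 6). This gives (E)-1-(2-hydroxy-4-methoxyphenyl)-3-[3-iodo-4-(methoxymethoxy)phenyl]prop-2-en-1-one F5.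
- The acetal is removed with HCl in MeOH at 50 °C for 30 min to give 3.

## Further compounds
F1 | step 2 | racemic 7-methoxy-2-[2-(4-methoxyphenyl)-1-benzofuran-5-yl]chroman-4-one | COc1ccc(-c2cc3cc(C4CC(=O)c5ccc(OC)cc5O4)ccc3o2)cc1
F2 | step 2 | (2R,4R)-cis-7-methoxy-2-[2-(4-methoxyphenyl)-1-benzofuran-5-yl]chroman-4-ol | COc1ccc(-c2cc3cc([C@H]4C[C@@H](O)c5ccc(OC)cc5O4)ccc3o2)cc1
F3 | step 2 | 2-(4-methoxyphenyl)-1-benzofuran-5-carbaldehyde | COc1ccc(-c2cc3cc(C=O)ccc3o2)cc1
F4 | step 1 | 3-iodo-4-(methoxymethoxy)benzaldehyde | COCOc1ccc(C=O)cc1I
F5 | step 1 | (E)-1-(2-hydroxy-4-methoxyphenyl)-3-[3-iodo-4-(methoxymethoxy)phenyl]prop-2-en-1-one | COCOc1ccc(/C=C/C(=O)c2ccc(OC)cc2O)cc1I
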